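**Retrosynthetic overview**
1. Ring A (the lactol) is unmasked last from a silyl ether and a dioxolane. The ring B carbinol comes from methyl addition to a ring B ketone.
2. The halves are joined at the α-carbon of the ring B ketone. A regiodefined enolate and a hydroazulenyl-acetaldehyde undergo aldol condensation, followed by 1,4-reduction.
3. That aldehyde comes from a ring C allylic alcohol by a Claisen rearrangement. This one step sets the two-carbon arm, its stereocentre and the ring C olefin position.
4. Key disconnection: SmI2 closes ring D by bonding a side-chain ketone carbon to the β-carbon of a cross-conjugated cycloheptadienone. Both carbons are acceptors, so one reacts with reversed polarity. The second enone is kept for line 3.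
5. Ring C arises by one-carbon enlargement of a cyclohexenone, made by asymmetric addition of a masked butanone homoenolate to a cyclohexadienone. The ring B enone takes a masked propanal homoenolate. Ring order: six-ring precursor, then C, then D; B is carried from a bought cyclohexenone; A is last.

Rings: A = lactol, B = cyclohexane, C = cycloheptene, D = cyclopentane.

Assumption: the lactol carbon epimerises freely through the open hydroxy aldehyde. The drawn anomer (equatorial OH, 2S) is taken as the form that is collected.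

**Step 1**
Reactants: 1 isobutyraldehyde; 2 ethyl vinyl ketone
Product: 4 2,4,4-trimethylcyclohex-2-en-1-one, via keto aldehyde 3 (not isolated)
Conditions: H2SO4 (cat.), toluene, reflux, Dean–Stark
Reagents that add atoms: none
Why: Robinson annulation (acid-catalysed Michael addition, then intramolecular aldol condensation) can close a six-membered ring only through the ethyl CH2, which puts the methyl on C-2; no stereocentre is formed.

**Step 2**
Reactants: 4 2,4,4-trimethylcyclohex-2-en-1-one
Product: 5 2,4,4-trimethylcyclohexa-2,5-dien-1-one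
Conditions: DDQ, 1,4-dioxane, reflux
Reagents that add atoms: none
Why: Quinone dehydrogenation runs through the α′-enol because the γ-carbon is quaternary, so only the cross-conjugated dienone can form.

**Step 3**
Reactants: 5 2,4,4-trimethylcyclohexa-2,5-dien-1-one; 6 2-(2-bromoethyl)-2-methyl-1,3-dioxolane
Product: 9 (5S)-2,4,4-trimethyl-5-[2-(2-methyl-1,3-dioxolan-2-yl)ethyl]cyclohex-2-en-1-one, via alkylmagnesium bromide 7 (not isolated), via diorganozinc 8 (not isolated)
Conditions: 6, Mg, THF, 25 °C; ZnCl2 (0.5 equiv), then 1,4-dioxane, filter; Cu(OTf)2 (2 mol %), (R)-BINOL-derived N,N-bis[(S)-1-phenylethyl]phosphoramidite (4 mol %), 5, toluene, −30 °C; H2O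
Reagents that add atoms: none
Why: In this copper-catalysed asymmetric conjugate addition of a dialkylzinc (a masked butanone homoenolate), the reagent attacks the unsubstituted enone arm because the α-methyl arm is far slower, and the ligand controls the face to set C-5 as S (the antipode of the ligand that gives (S)-3-ethylcyclohexanone is used).

**Step 4**
Reactants: 9 (5S)-2,4,4-trimethyl-5-[2-(2-methyl-1,3-dioxolan-2-yl)ethyl]cyclohex-2-en-1-one
Product: 11 trimethyl({(1R,5S,6S)-2,4,4-trimethyl-5-[2-(2-methyl-1,3-dioxolan-2-yl)ethyl]bicyclo[4.1.0]hept-2-en-1-yl}oxy)silane, via silyl dienol ether 10 (not isolated)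
Conditions: LiN(iPr)2, Me3SiCl, THF, −78 °C; crude, Et2Zn, CH2I2, CH2Cl2, 0 °C
Reagents that add atoms: chlorotrimethylsilane C[Si](C)(C)Cl; diiodomethane ICI
Why: C-6 is the only enolisable position, so one 2-silyloxydiene forms, and the electrophilic zinc carbenoid (Simmons–Smith cyclopropanation) attacks only its electron-rich enol-ether bond, anti to the side chain; the two new centres are erased in step 5.

**Step 5**
Reactants: 11 siloxycyclopropane
Product: 14 (5S)-2,4,4-trimethyl-5-(3-oxobutyl)cyclohepta-2,6-dien-1-one, via beta-chloro ketone 12 (not isolated), via ketal dienone 13 (not isolated)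
Conditions: FeCl3 (2.2 equiv), DMF, 0 → 25 °C; NaOAc, MeOH, reflux; 1 M HCl, THF, 25 °C
Reagents that add atoms: water O
Why: In this Saegusa-type oxidative ring expansion, FeCl3 cleaves the internal cyclopropane bond to the ring-enlarged secondary radical, which takes up chlorine; acetate E1cB then gives the enone and acid removes the ketal, leaving C-5 untouched.

**Step 6 (key step)**
Reactants: 14 (5S)-2,4,4-trimethyl-5-(3-oxobutyl)cyclohepta-2,6-dien-1-one
Product: 16 (3S,3aS,8aS)-3-hydroxy-3,6,8,8-tetramethyl-2,3,3a,4,8,8a-hexahydroazulen-5(1H)-one, via samarium dienolate 15 (not isolated)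
Conditions: SmI2 (2.2 equiv), HMPA, THF, −78 °C, slow addition of 14 (0.01 M), no proton source; then H2O (pH 7 buffer)
Reagents that add atoms: none
Why: In this reductive carbonyl–enone (ketyl–olefin) 5-exo cyclisation, electron transfer reverses the polarity of one of two acceptor carbons so that the ketone carbon bonds to the dienone β-carbon; the tether on C-8a forces the cis ring fusion (3aS), the bulky samarium alkoxide sits on the convex face anti to C-4 (3S, OH cis to both fusion H), and the product stays a dienolate until quench, which shields the second enone from reduction.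

**Step 7**
Reactants: 16 hydroxy enone
Product: 17 (1S,3aS,7R,8aS)-1,4,4,6-tetramethyl-1,2,3,3a,4,7,8,8a-octahydroazulene-1,7-diol
Conditions: (S)-2-methyl-CBS-oxazaborolidine (20 mol %), BH3·SMe2, THF, −40 °C; MeOH
Reagents that add atoms: none
Why: In this CBS 1,2-reduction the α-methyl-alkenyl side acts as the large group, so the (S)-catalyst gives the 7R carbinol, which matches the substrate's own preference for hydride attack on the convex face (the face of the fusion hydrogens).

**Step 8**
Reactants: 17 diol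
Product: 19 2-[(1S,3aS,5R,8aS)-1-hydroxy-1,4,4,6-tetramethyl-1,2,3,3a,4,5,8,8a-octahydroazulen-5-yl]acetaldehyde, via allyl vinyl ether 18 (not isolated)
Conditions: n-butyl vinyl ether (solvent), Pd(OCOCF3)2 (5 mol %), 4,7-diphenyl-1,10-phenanthroline (5 mol %), Et3N, 75 °C; concentrate; xylene, 150 °C, sealed tube
Reagents that add atoms: n-butyl vinyl ether C=COCCCC
Why: Transvinylation of the secondary allylic OH is followed by a Claisen [3,3] rearrangement, whose suprafacial shift transfers the 7R C–O configuration to the new C–C bond next to the gem-dimethyl carbon (5R) and moves the olefin exactly to the C-6/C-7 position of the target.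

**Step 9**
Reactants: 20 2-methylcyclohex-2-en-1-one
Product: 21 (1S)-2-methylcyclohex-2-en-1-ol
Conditions: (R)-2-methyl-CBS-oxazaborolidine (10 mol %), BH3·SMe2, THF, −20 °C; MeOH
Reagents that add atoms: none
Why: CBS reduction with the substituted alkene as the large group gives the S carbinol with the (R)-catalyst; this centre becomes the ring A/B C–O carbon.

**Step 10**
Reactants: 21 (1S)-2-methylcyclohex-2-en-1-ol
Product: 22 tert-butyl(dimethyl){[(1S)-2-methylcyclohex-2-en-1-yl]oxy}silane
Conditions: TBSCl, imidazole, DMF, 25 °C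
Reagents that add atoms: tert-butyldimethylsilyl chloride CC(C)(C)[Si](C)(C)Cl
Why: Standard silylation protects the carbinol from the next oxidation and supplies the bulky group that later steers the conjugate addition.

**Step 11**
Reactants: 22 silyl ether
Product: 23 (4S)-4-[(tert-butyldimethylsilyl)oxy]-3-methylcyclohex-2-en-1-one
Conditions: Rh2(caprolactamate)4 (1 mol %), t-BuOOH (70 % aq), K2CO3, CH2Cl2, 25 °C
Reagents that add atoms: tert-butyl hydroperoxide CC(C)(C)OO
Why: Radical allylic oxidation attacks the unhindered ring CH2, not the shielded silyloxy C–H or the methyl, to give the enone without touching the stereocentre.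

**Step 12**
Reactants: 23 silyloxy enone; 24 2-(2-bromoethyl)-1,3-dioxolane
Product: 26 {[(3S,4S)-4-[(tert-butyldimethylsilyl)oxy]-3-[2-(1,3-dioxolan-2-yl)ethyl]-3-methylcyclohex-1-en-1-yl]oxy}trimethylsilane, via alkylmagnesium bromide 25 (not isolated)
Conditions: 24, Mg, THF, 25 °C; CuBr·SMe2 (20 mol %), Me3SiCl, HMPA, THF, −78 → −40 °C; Et3N, cold aq NaHCO3
Reagents that add atoms: chlorotrimethylsilane C[Si](C)(C)Cl
Why: In this chlorosilane-accelerated copper-catalysed conjugate addition of a masked propanal homoenolate, the nucleophile enters anti to the C-4 silyloxy group, which sets the quaternary centre (3S, chain trans to O), and the enolate is trapped regiospecifically on the hindered side.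

**Step 13**
Reactants: 26 silyl enol ether (2 equiv); 19 aldehyde
Product: 30 (3S,4S)-4-[(tert-butyldimethylsilyl)oxy]-3-[2-(1,3-dioxolan-2-yl)ethyl]-2-{2-[(1S,3aS,5R,8aS)-1-hydroxy-1,4,4,6-tetramethyl-1,2,3,3a,4,5,8,8a-octahydroazulen-5-yl]ethylidene}-3-methylcyclohexan-1-one (E/Z mixture), via lithium enolate 27 (not isolated), via lithium aldolate 28 (not isolated), via beta-acetoxy ketone 29 (not isolated)
Conditions: 26, MeLi, THF, 0 °C; 19, −78 °C; Ac2O, −78 → 0 °C; DBU, 25 °C
Reagents that add atoms: none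
Why: This is a directed aldol condensation in which MeLi unmasks the regiodefined enolate, the small aldehyde adds even next to the quaternary carbon, and acetylation of the aldolate with E1cB loss of acetate gives the exocyclic enone, so the aldol stereocentres do not matter; the neutral tertiary OH is not acylated without an acyl-transfer catalyst.

**Step 14**
Reactants: 30 exocyclic enone
Product: 32 (2S,3S,4S)-4-[(tert-butyldimethylsilyl)oxy]-3-[2-(1,3-dioxolan-2-yl)ethyl]-2-{2-[(1S,3aS,5R,8aS)-1-hydroxy-1,4,4,6-tetramethyl-1,2,3,3a,4,5,8,8a-octahydroazulen-5-yl]ethyl}-3-methylcyclohexan-1-one, via triethylsilyl enol ether 31 (not isolated)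
Conditions: Et3SiH, RhCl(PPh3)3 (2 mol %), toluene, 50 °C; K2CO3, MeOH, 25 °C
Reagents that add atoms: none
Why: Rhodium-catalysed 1,4-hydrosilylation takes only the fixed s-cis enone and leaves the hindered ring C olefin (as in ionone-type 1,4-reductions), and basic methanolysis protonates C-2 axially and equilibrates it, so the chain ends equatorial (2S).

**Step 15**
Reactants: 32 ketone
Product: 33 (1R,2S,3S,4S)-4-[(tert-butyldimethylsilyl)oxy]-3-[2-(1,3-dioxolan-2-yl)ethyl]-2-{2-[(1S,3aS,5R,8aS)-1-hydroxy-1,4,4,6-tetramethyl-1,2,3,3a,4,5,8,8a-octahydroazulen-5-yl]ethyl}-1,3-dimethylcyclohexan-1-ol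
Conditions: MeLi, CeCl3 (4 equiv each), THF, −78 °C; H2O
Reagents that add atoms: methyllithium [Li]C
Why: In this organocerium 1,2-addition (low basicity, no enolisation) the axial trajectory is blocked by the syn-axial C-3 methyl, so methyl enters equatorially and the OH ends axial (1R).

**Step 16**
Reactants: 33 protected triol
Product: 35 (2S,4aS,5S,6R,8aS)-5-{2-[(1S,3aS,5R,8aS)-1-hydroxy-1,4,4,6-tetramethyl-1,2,3,3a,4,5,8,8a-octahydroazulen-5-yl]ethyl}-4a,6-dimethyloctahydro-2H-chromene-2,6-diol (target), via hydroxy aldehyde 34 (not isolated)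
Conditions: aq HF (48 %), MeCN, 0 → 25 °C
Reagents that add atoms: water O
Why: Acidic desilylation and acetal hydrolysis release a δ-hydroxy aldehyde that closes spontaneously to the trans-fused lactol (chain and O both equatorial), with the anomeric centre under thermodynamic control and the non-allylic tertiary alcohols surviving the mild acid.

**Compound list**
1 | isobutyraldehyde | CC(C)C=O | starting material
2 | ethyl vinyl ketone (pent-1-en-3-one) | CCC(=O)C=C | starting material
3 | 2,2-dimethyl-5-oxoheptanal | CCC(=O)CCC(C)(C)C=O | intermediate (not isolated)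
4 | 2,4,4-trimethylcyclohex-2-en-1-one | CC1=CC(C)(C)CCC1=O | intermediate
5 | 2,4,4-trimethylcyclohexa-2,5-dien-1-one | CC1=CC(C)(C)C=CC1=O | intermediate
6 | 2-(2-bromoethyl)-2-methyl-1,3-dioxolane | CC1(CCBr)OCCO1 | starting material
7 | [2-(2-methyl-1,3-dioxolan-2-yl)ethyl]magnesium bromide | CC1(CC[Mg]Br)OCCO1 | intermediate (not isolated)
8 | bis[2-(2-methyl-1,3-dioxolan-2-yl)ethyl]zinc | CC1(CC[Zn]CCC2(C)OCCO2)OCCO1 | intermediate (not isolated)
9 | (5S)-2,4,4-trimethyl-5-[2-(2-methyl-1,3-dioxolan-2-yl)ethyl]cyclohex-2-en-1-one | CC1=CC(C)(C)[C@@H](CCC2(C)OCCO2)CC1=O | intermediate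
10 | trimethyl({(3S)-4,4,6-trimethyl-3-[2-(2-methyl-1,3-dioxolan-2-yl)ethyl]cyclohexa-1,5-dien-1-yl}oxy)silane | CC1=CC(C)(C)[C@@H](CCC2(C)OCCO2)C=C1O[Si](C)(C)C | intermediate (not isolated)
11 | trimethyl({(1R,5S,6S)-2,4,4-trimethyl-5-[2-(2-methyl-1,3-dioxolan-2-yl)ethyl]bicyclo[4.1.0]hept-2-en-1-yl}oxy)silane | CC1=CC(C)(C)[C@@H](CCC2(C)OCCO2)[C@@H]2C[C@]12O[Si](C)(C)C | intermediate
12 | (5R)-6-chloro-2,4,4-trimethyl-5-[2-(2-methyl-1,3-dioxolan-2-yl)ethyl]cyclohept-2-en-1-one (both C-6 epimers; C-5 spatially as in 9) | CC1=CC(C)(C)[C@@H](CCC2(C)OCCO2)C(Cl)CC1=O | intermediate (not isolated)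
13 | (5S)-2,4,4-trimethyl-5-[2-(2-methyl-1,3-dioxolan-2-yl)ethyl]cyclohepta-2,6-dien-1-one | CC1=CC(C)(C)[C@@H](CCC2(C)OCCO2)C=CC1=O | intermediate (not isolated)
14 | (5S)-2,4,4-trimethyl-5-(3-oxobutyl)cyclohepta-2,6-dien-1-one | CC1=CC(C)(C)[C@@H](CCC(C)=O)C=CC1=O | intermediate
15 | bis(diiodosamarium) alkoxide–dienolate of 16 (trivalent samarium) | CC1=CC(C)(C)[C@H]2CC[C@](C)(O[Sm](I)I)[C@H]2C=C1O[Sm](I)I | intermediate (not isolated)
16 | (3S,3aS,8aS)-3-hydroxy-3,6,8,8-tetramethyl-2,3,3a,4,8,8a-hexahydroazulen-5(1H)-one | CC1=CC(C)(C)[C@H]2CC[C@](C)(O)[C@H]2CC1=O | intermediate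
17 | (1S,3aS,7R,8aS)-1,4,4,6-tetramethyl-1,2,3,3a,4,7,8,8a-octahydroazulene-1,7-diol | CC1=CC(C)(C)[C@H]2CC[C@](C)(O)[C@H]2C[C@H]1O | intermediate
18 | (1S,3aS,7R,8aS)-7-(ethenyloxy)-1,4,4,6-tetramethyl-1,2,3,3a,4,7,8,8a-octahydroazulen-1-ol | CC1=CC(C)(C)[C@H]2CC[C@](C)(O)[C@H]2C[C@H]1OC=C | intermediate (not isolated)
19 | 2-[(1S,3aS,5R,8aS)-1-hydroxy-1,4,4,6-tetramethyl-1,2,3,3a,4,5,8,8a-octahydroazulen-5-yl]acetaldehyde | CC1=CC[C@H]2[C@H](CC[C@]2(C)O)C(C)(C)[C@@H]1CC=O | intermediate
20 | 2-methylcyclohex-2-en-1-one | CC1=CCCCC1=O | starting material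
21 | (1S)-2-methylcyclohex-2-en-1-ol | CC1=CCCC[C@@H]1O | intermediate
22 | tert-butyl(dimethyl){[(1S)-2-methylcyclohex-2-en-1-yl]oxy}silane | CC1=CCCC[C@@H]1O[Si](C)(C)C(C)(C)C | intermediate
23 | (4S)-4-[(tert-butyldimethylsilyl)oxy]-3-methylcyclohex-2-en-1-one | CC1=CC(=O)CC[C@@H]1O[Si](C)(C)C(C)(C)C | intermediate
24 | 2-(2-bromoethyl)-1,3-dioxolane | BrCCC1OCCO1 | starting material
25 | [2-(1,3-dioxolan-2-yl)ethyl]magnesium bromide | Br[Mg]CCC1OCCO1 | intermediate (not isolated)
26 | {[(3S,4S)-4-[(tert-butyldimethylsilyl)oxy]-3-[2-(1,3-dioxolan-2-yl)ethyl]-3-methylcyclohex-1-en-1-yl]oxy}trimethylsilane | C[Si](C)(C)OC1=C[C@](C)(CCC2OCCO2)[C@@H](O[Si](C)(C)C(C)(C)C)CC1 | intermediate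
27 | lithium enolate corresponding to 26 | [Li]OC1=C[C@](C)(CCC2OCCO2)[C@@H](O[Si](C)(C)C(C)(C)C)CC1 | intermediate (not isolated)
28 | lithium aldolate of 27 and 19 (epimers at the two new centres) | CC1=CC[C@H]2[C@H](CC[C@]2(C)O)C(C)(C)[C@@H]1CC(O[Li])C1[C@](C)(CCC2OCCO2)[C@@H](O[Si](C)(C)C(C)(C)C)CCC1=O | intermediate (not isolated)
29 | acetate of the aldol (epimers at the two new centres) | CC1=CC[C@H]2[C@H](CC[C@]2(C)O)C(C)(C)[C@@H]1CC(OC(C)=O)C1[C@](C)(CCC2OCCO2)[C@@H](O[Si](C)(C)C(C)(C)C)CCC1=O | intermediate (not isolated)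
30 | exocyclic enone (name in step 13; E/Z mixture) | CC1=CC[C@H]2[C@H](CC[C@]2(C)O)C(C)(C)[C@@H]1CC=C1[C@](C)(CCC2OCCO2)[C@@H](O[Si](C)(C)C(C)(C)C)CCC1=O | intermediate
31 | triethylsilyl enol ether of 32 (tetrasubstituted ring enol ether) | CC1=CC[C@H]2[C@H](CC[C@]2(C)O)C(C)(C)[C@@H]1CCC1=C(O[Si](CC)(CC)CC)CC[C@H](O[Si](C)(C)C(C)(C)C)[C@@]1(C)CCC1OCCO1 | intermediate (not isolated)
32 | (2S,3S,4S)-ketone (name in step 14) | CC1=CC[C@H]2[C@H](CC[C@]2(C)O)C(C)(C)[C@@H]1CC[C@H]1[C@](C)(CCC2OCCO2)[C@@H](O[Si](C)(C)C(C)(C)C)CCC1=O | intermediate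
33 | (1R,2S,3S,4S)-tertiary alcohol (name in step 15) | CC1=CC[C@H]2[C@H](CC[C@]2(C)O)C(C)(C)[C@@H]1CC[C@H]1[C@](C)(CCC2OCCO2)[C@@H](O[Si](C)(C)C(C)(C)C)CC[C@@]1(C)O | intermediate
34 | open hydroxy aldehyde form of 35 | CC1=CC[C@H]2[C@H](CC[C@]2(C)O)C(C)(C)[C@@H]1CC[C@H]1[C@](C)(CCC=O)[C@@H](O)CC[C@@]1(C)O | intermediate (not isolated)
35 | CNP0167351.1 (name in step 16) | CC1=CC[C@H]2[C@H](CC[C@]2(C)O)C(C)(C)[C@@H]1CC[C@H]1[C@]2(C)CC[C@@H](O)O[C@H]2CC[C@@]1(C)O | target

**Totals**
Total step count: 16.
Longest linear sequence: 12 (steps 1–8, then 13–16).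

**Three steps most likely to fail**

Step 6. Several side reactions can compete with the closure: simple 1,4-reduction, intermolecular β,β-coupling, closure on the other enone terminus to a bridged six-membered ring, and the wrong carbinol epimer through chelation.
The fallback sets out from 14 and returns at 16. It replaces electron transfer by hydrogen-atom transfer.
- The methyl ketone is converted with LiN(SiMe3)2 and TBSCl (THF–HMPA, −78 °C) into the kinetic terminal silyl enol ether F1.
- Fe(acac)3 and PhSiH3 in EtOH at 60 °C deliver H to the CH2 of the electron-rich enol ether only. The neutral α-silyloxy tertiary radical then closes 5-exo on the same β-carbon to give the cyclised silyl ether F2.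
- HF·pyridine frees 16.

Step 8. The new bond forms next to a quaternary carbon. Thermal loss of acetaldehyde to a diene, or sluggish vinylation, may win.
The fallback sets out from 17 and returns at 19. It uses a carbamate-directed syn-SN2′ displacement instead of a sigmatropic shift.
- PhNCO acylates the secondary OH to the N-phenylcarbamate F3.
- Deprotonation with MeLi and treatment with LiCu(CH=CHOEt)2, made from (Z)-2-ethoxyvinyllithium and CuI, delivers the masked acetaldehyde unit on the face of the carbamate. The olefin shifts and the (Z)-enol ether F4 results.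
- Wet oxalic acid on silica hydrolyses F4 to 19.

Step 13. The enolate carbon is neopentyl-like, and the exocyclic enone suffers allylic strain against the quaternary centre. Retro-aldol or incomplete elimination is therefore possible.
The fallback sets out from 19, together with enolate 27 made from 26, and returns at 32, so steps 13 and 14 are both bypassed.
- NaBH4 reduces 19 to the primary alcohol F5.
- I2, PPh3 and imidazole give the primary iodide F6.
- Enolate 27 (3 equiv, THF–HMPA, −40 → 0 °C) is alkylated by F6, and K2CO3 in MeOH equilibrates the α-centre to 32.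

**Further compounds**
F1 | step 6 | (5S)-5-{3-[(tert-butyldimethylsilyl)oxy]but-3-en-1-yl}-2,4,4-trimethylcyclohepta-2,6-dien-1-one | CC1=CC(C)(C)[C@@H](CCC(=C)O[Si](C)(C)C(C)(C)C)C=CC1=O
F2 | step 6 | tert-butyldimethylsilyl ether of 16 at the tertiary oxygen | CC1=CC(C)(C)[C@H]2CC[C@](C)(O[Si](C)(C)C(C)(C)C)[C@H]2CC1=O
F3 | step 8 | 7-O-(N-phenylcarbamate) of 17 | CC1=CC(C)(C)[C@H]2CC[C@](C)(O)[C@H]2C[C@H]1OC(=O)Nc1ccccc1
F4 | step 8 | (1S,3aS,5R,8aS)-5-[(Z)-2-ethoxyethenyl]-1,4,4,6-tetramethyl-1,2,3,3a,4,5,8,8a-octahydroazulen-1-ol | CC1=CC[C@H]2[C@H](CC[C@]2(C)O)C(C)(C)[C@@H]1/C=C\OCC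
F5 | step 13 | (1S,3aS,5R,8aS)-5-(2-hydroxyethyl)-1,4,4,6-tetramethyl-1,2,3,3a,4,5,8,8a-octahydroazulen-1-ol | CC1=CC[C@H]2[C@H](CC[C@]2(C)O)C(C)(C)[C@@H]1CCO
F6 | step 13 | (1S,3aS,5R,8aS)-5-(2-iodoethyl)-1,4,4,6-tetramethyl-1,2,3,3a,4,5,8,8a-octahydroazulen-1-ol | CC1=CC[C@H]2[C@H](CC[C@]2(C)O)C(C)(C)[C@@H]1CCI
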